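**Strategy.** The plan reads ring B (labdane numbering) as a cyclobutanone plus propyne. The carbinol carbon C6 and the side-chain-bearing C9 both sit next to the ring fusion (C5–C10) and flank the C7=C8 alkene. Ring B can therefore be made by inserting the two alkyne carbons into the C6–C9 bond of a four-membered ketone (C6, C5, C10, C9) fused to ring A. One nickel-catalysed step forms C6–C7 and C8–C9, gives the 7-en-6-one and keeps C9 intact. The precursor is a cis-fused 8-alkylbicyclo[4.2.0]octan-7-one, assembled by an enantioselective allenoate–alkene [2+2] cycloaddition and enolate alkylation with an iodide cut from (R)-linalool.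

Key step: step 10

Assumption: the enantiomer of the oxazaborolidine catalyst in step 7 is chosen so that the (1R,6R) cyclobutane forms.

Step 1
Reactants: 1 (R)-(−)-linalool
Product: 2 (3R)-3,7-dimethyl-3-[(triethylsilyl)oxy]octa-1,6-diene
Conditions: TESOTf, 2,6-lutidine, CH2Cl2, −78 °C to 0 °C
Reagents that add atoms: triethylsilyl trifluoromethanesulfonate, CC[Si](CC)(CC)OS(=O)(=O)C(F)(F)F
Why: A silyl triflate with a hindered pyridine base should silylate the tertiary allylic alcohol without touching the C13 stereocentre (silyl ether protection).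

Step 2
Reactants: 2 (3R)-3,7-dimethyl-3-[(triethylsilyl)oxy]octa-1,6-diene
Product: 3 (4R)-4-methyl-4-[(triethylsilyl)oxy]hex-5-enal
Conditions: O3 (1.0 equiv, dosed as a cold CH2Cl2 solution), pyridine, CH2Cl2, −78 °C
Reagents that add atoms: ozone, [O-][O+]=O
Why: The electron-rich trisubstituted alkene should take up ozone far faster than the vinyl group, and pyridine-mediated ozonolysis should give the aldehyde directly without a separate reduction.

Step 3
Reactants: 3 (4R)-4-methyl-4-[(triethylsilyl)oxy]hex-5-enal
Product: 4 (4R)-4-methyl-4-[(triethylsilyl)oxy]hex-5-enoic acid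
Conditions: NaClO2, NaH2PO4, 2-methylbut-2-ene, t-BuOH/H2O, 0 °C to rt
Reagents that add atoms: sodium chlorite, [Na+].[O-]Cl=O
Why: Pinnick oxidation should convert the aldehyde into the acid under buffered conditions that spare the silyl ether and the vinyl group.

Step 4
Reactants: 4 (4R)-4-methyl-4-[(triethylsilyl)oxy]hex-5-enoic acid
Product: 6 (3R)-5-iodo-3-methyl-3-[(triethylsilyl)oxy]pent-1-ene, via thiohydroxamate ester 5 (not isolated)
Conditions: N-hydroxypyridine-2-thione, DCC, DMAP (cat.), CH2Cl2, rt, dark; then CHI3, hν (tungsten lamp), 40 °C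
Reagents that add atoms: triiodomethane (iodoform), IC(I)I
Why: Barton decarboxylation of the thiohydroxamate ester should give a primary radical that abstracts iodine from iodoform, shortening the chain by one carbon (radical iododecarboxylation).

Step 5
Reactants: 7 2,2,6-trimethylcyclohexan-1-one
Product: 8 2,6,6-trimethylcyclohex-1-en-1-yl trifluoromethanesulfonate
Conditions: Tf2O, 2,6-di-tert-butyl-4-methylpyridine, CH2Cl2, 0 °C to rt
Reagents that add atoms: trifluoromethanesulfonic anhydride, O=S(=O)(OS(=O)(=O)C(F)(F)F)C(F)(F)F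
Why: The ketone can enolise only towards the methyl-bearing carbon, so triflation should give a single enol triflate.

Step 6
Reactants: 8 2,6,6-trimethylcyclohex-1-en-1-yl trifluoromethanesulfonate
Product: 9 1,3,3-trimethylcyclohex-1-ene
Conditions: Pd(OAc)2 (5 mol %), PPh3, HCO2H, n-Bu3N, DMF, 60 °C
Reagents that add atoms: none
Why: Palladium-catalysed hydride transfer from formate should reduce the enol triflate to the alkene without moving the double bond.

Step 7
Reactants: 9 1,3,3-trimethylcyclohex-1-ene; 10 ethyl buta-2,3-dienoate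
Product: 11 ethyl (2E)-2-[(1R,6R)-1,5,5-trimethylbicyclo[4.2.0]octan-7-ylidene]acetate (cis-fused)
Conditions: B-(o-tolyl)-α,α-diphenylprolinol oxazaborolidine (20 mol %, enantiomer giving the 1R,6R cyclobutane), AlBr3 (16 mol %), CH2Cl2, −78 °C to −20 °C
Reagents that add atoms: none
Why: In the Lewis acid-catalysed allenoate–alkene [2+2] cycloaddition the central allenoate carbon should bond to the less substituted alkene carbon (C5) and the CH2 terminus should close on the tertiary carbon (C10); suprafacial addition fixes the cis fusion, and the chiral oxazaborolidine selects the alkene face and thus C10 and C5.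

Step 8
Reactants: 11 ethyl (2E)-2-[(1R,6R)-1,5,5-trimethylbicyclo[4.2.0]octan-7-ylidene]acetate
Product: 12 (1R,6R)-1,5,5-trimethylbicyclo[4.2.0]octan-7-one
Conditions: O3, pyridine, CH2Cl2, −78 °C
Reagents that add atoms: ozone, [O-][O+]=O
Why: Ozonolysis of the exocyclic enoate double bond should unmask the cyclobutanone under neutral conditions that do not enolise the ring stereocentres.

Step 9
Reactants: 12 (1R,6R)-1,5,5-trimethylbicyclo[4.2.0]octan-7-one; 6 (3R)-5-iodo-3-methyl-3-[(triethylsilyl)oxy]pent-1-ene
Product: 14 (1R,6R,8R)-1,5,5-trimethyl-8-{(3R)-3-methyl-3-[(triethylsilyl)oxy]pent-4-en-1-yl}bicyclo[4.2.0]octan-7-one, via lithium enolate 13 (not isolated)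
Conditions: LiN(i-Pr)2, THF, −78 °C; then 6, DMPU, −78 °C to −20 °C
Reagents that add atoms: none
Why: Kinetic deprotonation should occur at the CH2 group C9 (C5 is a hindered ring-fusion methine), and the enolate should be alkylated on the face syn to the angular methyl group, away from ring A and its gem-dimethyl carbon, which sets C9 (enolate alkylation).

Step 10
Reactants: 14 (1R,6R,8R)-1,5,5-trimethyl-8-{(3R)-3-methyl-3-[(triethylsilyl)oxy]pent-4-en-1-yl}bicyclo[4.2.0]octan-7-one; 15 propyne
Product: 16 (13R)-13-[(triethylsilyl)oxy]-5β-labda-7,14-dien-6-one (cis-fused)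
Conditions: Ni(cod)2 (10 mol %), PCy3 (20 mol %), toluene, 100 °C, sealed vessel; propyne (3 equiv) added as a toluene solution over 6 h
Reagents that add atoms: none
Why: Oxidative cyclisation of the strained C6 carbonyl and propyne on zerovalent nickel should give an oxanickelacyclopentene in which C6 is bonded to the unsubstituted alkyne carbon C7 and the methyl-bearing carbon C8 sits on nickel; β-carbon elimination then breaks the C6–C9 bond of the four-membered ring and reductive elimination joins C8 to C9. The closest known reaction type is the nickel-catalysed intermolecular insertion of alkynes into cyclobutanones. Ring B is closed as a formal [4+2] two-carbon ring expansion of the cyclobutanone (C6, C5, C10, C9) to the cyclohexenone. No stereocentre is created: C9 passes from carbon to nickel to carbon with retention and C10 and C5 are untouched, so the cis fusion of 14 is carried into 16. The step needs cleavage of C6–C9 over C6–C5, which the two quaternary neighbours of C5 (C4 and C10) should enforce, and it needs the hydrogen-bearing alkyne carbon next to the carbonyl, which follows from the larger substituent lying on nickel. Slow dosing of propyne should keep alkyne oligomerisation behind insertion, and the hindered vinyl group of the side chain is a far poorer partner than the alkyne.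

Step 11
Reactants: 16 (13R)-13-[(triethylsilyl)oxy]-5β-labda-7,14-dien-6-one
Product: 17 (13R)-13-[(triethylsilyl)oxy]labda-7,14-dien-6-one (trans-fused, 5α-H)
Conditions: NaOMe (0.2 equiv), MeOH, 0 °C to rt
Reagents that add atoms: none
Why: Mild base should enolise the α′ position C5 so that the ketone settles in the more stable trans-fused decalin, while the less acidic γ position C9 is left untouched (epimerisation under thermodynamic control).

Step 12
Reactants: 17 (13R)-13-[(triethylsilyl)oxy]labda-7,14-dien-6-one
Product: 18 (13R)-13-[(triethylsilyl)oxy]labda-7,14-dien-6β-ol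
Conditions: NaBH4, CeCl3·7H2O, MeOH, −78 °C to −20 °C
Reagents that add atoms: none
Why: Luche reduction is 1,2-selective and hydride should enter from the α face because the β face of C6 is screened by the axial C10 and C4 methyl groups, giving the axial 6β alcohol.

Step 13
Reactants: 18 (13R)-13-[(triethylsilyl)oxy]labda-7,14-dien-6β-ol; 19 butanoic acid
Product: 20 (13R)-13-[(triethylsilyl)oxy]labda-7,14-dien-6α-yl butanoate
Conditions: PPh3, DIAD, toluene, 0 °C to 50 °C
Reagents that add atoms: none
Why: In the Mitsunobu reaction butanoate should displace the oxyphosphonium from the open α face with inversion, giving the equatorial 6α ester.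

Step 14
Reactants: 20 (13R)-13-[(triethylsilyl)oxy]labda-7,14-dien-6α-yl butanoate
Product: 21 (13R)-13-hydroxylabda-7,14-dien-6α-yl butanoate (target)
Conditions: TBAF, AcOH, THF, 0 °C to rt
Reagents that add atoms: none
Why: Buffered fluoride should cleave the tertiary triethylsilyl ether and leave the hindered secondary ester in place (silyl ether deprotection).

Compound list
1 | (R)-(−)-linalool, (3R)-3,7-dimethylocta-1,6-dien-3-ol | C=C[C@](C)(O)CCC=C(C)C | starting material
2 | (3R)-3,7-dimethyl-3-[(triethylsilyl)oxy]octa-1,6-diene | C=C[C@](C)(O[Si](CC)(CC)CC)CCC=C(C)C | intermediate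
3 | (4R)-4-methyl-4-[(triethylsilyl)oxy]hex-5-enal | C=C[C@](C)(O[Si](CC)(CC)CC)CCC=O | intermediate
4 | (4R)-4-methyl-4-[(triethylsilyl)oxy]hex-5-enoic acid | C=C[C@](C)(O[Si](CC)(CC)CC)CCC(=O)O | intermediate
5 | 2-thioxopyridin-1(2H)-yl (4R)-4-methyl-4-[(triethylsilyl)oxy]hex-5-enoate (thiohydroxamate ester, not isolated) | C=C[C@](C)(O[Si](CC)(CC)CC)CCC(=O)On1ccccc1=S | intermediate
6 | (3R)-5-iodo-3-methyl-3-[(triethylsilyl)oxy]pent-1-ene | C=C[C@](C)(O[Si](CC)(CC)CC)CCI | intermediate
7 | 2,2,6-trimethylcyclohexan-1-one (racemic) | CC1CCCC(C)(C)C1=O | starting material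
8 | 2,6,6-trimethylcyclohex-1-en-1-yl trifluoromethanesulfonate | CC1=C(OS(=O)(=O)C(F)(F)F)C(C)(C)CCC1 | intermediate
9 | 1,3,3-trimethylcyclohex-1-ene | CC1=CC(C)(C)CCC1 | intermediate
10 | ethyl buta-2,3-dienoate | C=C=CC(=O)OCC | starting material
11 | ethyl (2E)-2-[(1R,6R)-1,5,5-trimethylbicyclo[4.2.0]octan-7-ylidene]acetate (cis-fused; ring-fusion H and methyl on the same face) | C1/C(=C\C(=O)OCC)[C@@H]2C(C)(C)CCC[C@]12C | intermediate
12 | (1R,6R)-1,5,5-trimethylbicyclo[4.2.0]octan-7-one (cis-fused) | C1C(=O)[C@@H]2C(C)(C)CCC[C@]12C | intermediate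
13 | lithium (1R,6R)-1,5,5-trimethylbicyclo[4.2.0]oct-7-en-7-olate (not isolated) | C1=C([O-])[C@@H]2C(C)(C)CCC[C@]12C.[Li+] | intermediate
14 | (1R,6R,8R)-1,5,5-trimethyl-8-{(3R)-3-methyl-3-[(triethylsilyl)oxy]pent-4-en-1-yl}bicyclo[4.2.0]octan-7-one (side chain cis to the ring-fusion methyl) | C=C[C@](C)(O[Si](CC)(CC)CC)CC[C@H]1C(=O)[C@@H]2C(C)(C)CCC[C@]12C | intermediate
15 | propyne | CC#C | starting material
16 | (13R)-13-[(triethylsilyl)oxy]-5β-labda-7,14-dien-6-one, (4S,4aR,8aR)-configured cis-fused hexahydronaphthalen-1(4H)-one | C=C[C@](C)(O[Si](CC)(CC)CC)CC[C@H]1C(C)=CC(=O)[C@@H]2C(C)(C)CCC[C@]12C | intermediate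
17 | (13R)-13-[(triethylsilyl)oxy]labda-7,14-dien-6-one, (4S,4aR,8aS)-configured trans-fused enone | C=C[C@](C)(O[Si](CC)(CC)CC)CC[C@H]1C(C)=CC(=O)[C@H]2C(C)(C)CCC[C@]12C | intermediate
18 | (13R)-13-[(triethylsilyl)oxy]labda-7,14-dien-6β-ol (axial alcohol) | C=C[C@](C)(O[Si](CC)(CC)CC)CC[C@H]1C(C)=C[C@@H](O)[C@H]2C(C)(C)CCC[C@]12C | intermediate
19 | butanoic acid | CCCC(=O)O | starting material
20 | (13R)-13-[(triethylsilyl)oxy]labda-7,14-dien-6α-yl butanoate | C=C[C@](C)(O[Si](CC)(CC)CC)CC[C@H]1C(C)=C[C@H](OC(=O)CCC)[C@H]2C(C)(C)CCC[C@]12C | intermediate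
21 | (13R)-13-hydroxylabda-7,14-dien-6α-yl butanoate, (1S,4S,4aR,8aS)-4-[(3R)-3-hydroxy-3-methylpent-4-en-1-yl]-3,4a,8,8-tetramethyl-1,4,4a,5,6,7,8,8a-octahydronaphthalen-1-yl butanoate | C=C[C@](C)(O)CC[C@H]1C(C)=C[C@H](OC(=O)CCC)[C@H]2C(C)(C)CCC[C@]12C | target

Total step count: 14. Longest linear sequence: 10 steps (steps 5 to 14 from ketone 7; equally steps 1 to 4 and 9 to 14 from linalool).

Steps most likely to fail

Step 10. Propyne may oligomerise on nickel faster than it inserts. The metal may also open the C6–C5 bond instead of C6–C9, or the alkylnickel may lose a β-hydrogen before reductive elimination. The fallback makes the same two bonds by a polar two-carbon ring enlargement and sets out from 14. Condensation with pyrrolidine (TiCl4, Et2O) gives the pyrrolidine enamine F1. Heating with methyl but-2-ynoate joins C9 to the methyl-bearing alkyne carbon and C6 to the ester-bearing carbon in one [2+2] cycloaddition, and the strained bicyclohexene opens to the aminocyclohexadiene ester F2. Aqueous acetic acid hydrolyses this to the β-keto ester F3. Krapcho dealkoxycarbonylation (LiCl, wet DMSO, 130 °C) and the methoxide treatment of step 11 then conjugate the alkene, protonate C9 from the α face and set the trans fusion, so the route is rejoined at 17.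

Step 7. The alkene carbon that must attack the allenoate is flanked by a quaternary carbon, so the cycloaddition may be slow or show poor facial discrimination. The fallback sets out from 9 and uses dichloroketene (Cl3CCOCl, Zn(Cu), Et2O), which adds to hindered alkenes with the same regiochemistry, to give the dichlorocyclobutanone F4 together with its mirror image F5. Zn in AcOH removes the chlorine atoms and gives 12 together with its mirror image F6. Preparative HPLC on a chiral stationary phase separates the enantiomers and the route is rejoined at 12.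

Step 13. Activation of the hindered axial allylic alcohol may end in elimination towards a diene instead of substitution. The fallback sets out from 18 and epimerises C6 under thermodynamic control by reversible ruthenium-catalysed dehydrogenation and hydrogenation ((η5-C5Ph5)Ru(CO)2Cl, KOt-Bu, toluene, 60 °C) to the equatorial 6α-alcohol F7. Acylation with butanoic anhydride (DMAP, Et3N, CH2Cl2) rejoins the route at 20.

Further compounds
F1 | step 10 | pyrrolidine enamine of 14 (C6=C9 double bond, nitrogen on C6, ring fusion as in 14) | C=C[C@](C)(O[Si](CC)(CC)CC)CCC1=C(N3CCCC3)[C@@H]2C(C)(C)CCC[C@]12C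
F2 | step 10 | ring-enlarged aminodiene ester (ring B: C6 bearing pyrrolidine, C6=C7, methyl ester on C7, C8=C9, methyl on C8; cis fusion) | C=C[C@](C)(O[Si](CC)(CC)CC)CCC1=C(C)C(C(=O)OC)=C(N3CCCC3)[C@@H]2C(C)(C)CCC[C@]12C
F3 | step 10 | β-keto ester from hydrolysis of F2 (C6 ketone, methyl ester on C7, C8=C9 alkene; cis fusion) | C=C[C@](C)(O[Si](CC)(CC)CC)CCC1=C(C)C(C(=O)OC)C(=O)[C@@H]2C(C)(C)CCC[C@]12C
F4 | step 7 | 8,8-dichloro-1,5,5-trimethylbicyclo[4.2.0]octan-7-one with the ring-fusion configuration of 12 | ClC1(Cl)C(=O)[C@@H]2C(C)(C)CCC[C@]12C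
F5 | step 7 | mirror image of F4 | ClC1(Cl)C(=O)[C@H]2C(C)(C)CCC[C@@]12C
F6 | step 7 | (1S,6S)-1,5,5-trimethylbicyclo[4.2.0]octan-7-one, mirror image of 12 | C1C(=O)[C@H]2C(C)(C)CCC[C@@]12C
F7 | step 13 | (13R)-13-[(triethylsilyl)oxy]labda-7,14-dien-6α-ol (equatorial alcohol) | C=C[C@](C)(O[Si](CC)(CC)CC)CC[C@H]1C(C)=C[C@H](O)[C@H]2C(C)(C)CCC[C@]12C
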